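The constants are still hidden, so the time scales come from the eta run, which is this flask followed up to 80.0 min.

- eta: substrate 1.5 M; partner 1.2 equiv; free catalyst 0.69 mol%; the very flask that is asked about, followed so far
- flask: substrate 1.5 M; partner 1.20 equiv; free catalyst 0.69 mol%; time 3.0 h

eta run (percent of the substrate charged)

| time / min | over-reaction product / % | substrate / % | target / % | catalyst intermediate B / % | catalyst intermediate A / % |
|---|---|---|---|---|---|
| 6.00 | 1.1 | 98.2 | 1.3 | 0.2 | 0 |
| 12.0 | 0.7 | 96.8 | 2.4 | 0 | 0.4 |
| 30.0 | 1.6 | 93.4 | 6.4 | 1.5 | 0.4 |
| 80.0 | 0.2 | 88.2 | 12.0 | 0.4 | 0 |

(readings scatter by 1 percentage point)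

- the species in which most of what was charged as substrate, at 3.0 h sits (over-reaction product / substrate / target / catalyst intermediate B / catalyst intermediate A)
- the largest share itself, whichever of these holds it, in percent of the substrate charged

- a reading or a percentage of target counts all its forms, free or not

1. Fastest rung: over the first 30.0 min, each catalyst unit turns over once per 3.14 min on the mean. Catalyst intermediates A and B together hold at most 0.69 mol% of the substrate, less than the scatter, so their readings are noise.
2. Middle rung: let k be the pseudo-first-order constant of the substrate, the slope of ln(charged/left) against time. It reads 0.137 h⁻¹ up to 30.0 min, then 0.0687 h⁻¹ up to 80.0 min, half as much. The flask slows within the readings.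
3. Slowest rung: 1/k reads 14.6 h, longer than 3.0 h, so substrate stays the main holder.
4. My own reckoning replaces the rest of the curve by that late mean. This gives Λ = 0.240, the logarithmic loss ln(charged/left) at 3.0 h, and 78.7% left. The mean constant of the whole 80.0 min gives 75.4%, which shows the size of the error. As a working assumption, with the share of the catalyst in each form following the same time course, Λ scales with the catalyst loading.
5. The forecast says substrate at 80%, range 73% to 86%, above my figure: “Substrate clearly still holds the most.”

The flask gives:

    substrate + free catalyst → catalyst intermediate A (k = 36.9 L mol⁻¹ h⁻¹)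
    partner + catalyst intermediate A → catalyst intermediate B (k = 33.7 L mol⁻¹ h⁻¹)
    catalyst intermediate B → free catalyst + target (k = 35.5 h⁻¹)
    free catalyst → spent catalyst (k = 0.852 h⁻¹)
    partner + target → over-reaction product (k = 0.0276 L mol⁻¹ h⁻¹)
    crystals ⇌ target, rate k6*(cs6 - [target]) while solid is left; crystals form when [target] > cs6 (solubility = 0.440 M, k = 41.0 h⁻¹)

At 3.0 h the flask holds 78.3% as substrate, so Λ is 0.245 against the reckoned 0.240, and the forecast stands. The neighbouring flask changes the free catalyst to 2.8 mol%, with the other charges and the time held. Scaling Λ by the loading gives 0.974, hence 37.7% substrate left. The neighbouring flask holds 32.5% substrate, so its Λ of 1.12 is larger than the scaled one. In the neighbouring flask the largest share has moved to target, at 64.6%.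

The numbers in the tables were computed with made-up constants; the scatter is artificial.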